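## Retrosynthetic overview

1. No ring is formed: the coumarin bicycle (benzene ring A fused to pyranone ring B) is bought intact as 7-hydroxycoumarin 1, which is iodinated at C8 (2) and O-methylated (3).
2. C8–C(sp) disconnection: 3 and 2-methylbut-3-yn-2-ol 4 are joined by Sonogashira coupling to alkynol 5, which already holds all five side-chain carbons (C1' is the carbon on C8, C2' the next one).
3. I–O disconnection of the acyloxy donor: PhI(OAc)2 6 and 3-methylbut-2-enoic acid 7 give, through 8, the trivalent iodine reagent 9.
4. Key disconnection (new step): the C1'=O ketone and the C2'–O enol ester bond are made in one pot from 5 + 9, through 10 and 11, to give kimcuongin 12.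

Assumption: the target SMILES holds no stereocentre and no E/Z-defined double bond (both alkenes carry geminal methyl pairs), so the compound is achiral and only its constitution has to be made.

## Route

Step 1
Reactants: 1 7-hydroxy-2H-chromen-2-one (umbelliferone)
Product: 2 7-hydroxy-8-iodo-2H-chromen-2-one
Conditions: I2 (1.0 equiv), KI, 20% aq. NH3, 0 °C to rt; acidic work-up
Reagents that add atoms: iodine, I-I
Why: Electrophilic aromatic iodination (SEAr): under aqueous ammonia the 7-oxygen is ionised and steers iodine to C8, the ortho position between the two ring oxygens and the most nucleophilic site of umbelliferone, while a single equivalent of I2 holds back 6,8-di-iodination.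

Step 2
Reactants: 2 7-hydroxy-8-iodo-2H-chromen-2-one
Product: 3 8-iodo-7-methoxy-2H-chromen-2-one
Conditions: MeI (1.5 equiv), K2CO3 (2 equiv), acetone, reflux
Reagents that add atoms: iodomethane, CI
Why: Williamson ether synthesis: the acidic 7-OH is O-methylated by SN2 attack on MeI under K2CO3, and neither the lactone nor the aryl iodide reacts under these mild conditions.

Step 3
Reactants: 3 8-iodo-7-methoxy-2H-chromen-2-one; 4 2-methylbut-3-yn-2-ol
Product: 5 8-(3-hydroxy-3-methylbut-1-yn-1-yl)-7-methoxy-2H-chromen-2-one
Conditions: PdCl2(PPh3)2 (3 mol %), CuI (6 mol %), Et3N (3 equiv), THF, 50 °C, Ar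
Reagents that add atoms: none
Why: Sonogashira coupling: the aryl iodide adds oxidatively to zerovalent palladium despite its two ortho oxygens, the alkyne is delivered from copper, and the methylated phenol cannot cyclise onto the alkyne to a furocoumarin.

Step 4
Reactants: 6 (diacetoxyiodo)benzene, PhI(OAc)2; 7 3-methylbut-2-enoic acid (2.1 equiv)
Product: 9 [bis(3-methylbut-2-enoyloxy)iodo]benzene, via mixed acetate iodane 8 (not isolated)
Conditions: PhCl, 50 °C, 20 mbar (AcOH distilled off), dark
Reagents that add atoms: none
Why: Carboxylate ligand exchange at trivalent iodine: the exchange is an equilibrium that passes through 8 and is pulled to 9 by distilling off the more volatile acetic acid, and the electron-poor enoate double bond is inert to the iodane without Lewis acid activation.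

Step 5
Reactants: 5 8-(3-hydroxy-3-methylbut-1-yn-1-yl)-7-methoxy-2H-chromen-2-one; 9 [bis(3-methylbut-2-enoyloxy)iodo]benzene (1.3 equiv)
Product: 12 kimcuongin [1-(7-methoxy-2-oxo-2H-chromen-8-yl)-3-methyl-1-oxobut-2-en-2-yl 3-methylbut-2-enoate], via VO(OSiPh3)2 allenolate 10 (not isolated), via alkenyl iodane 11 (not isolated)
Conditions: VO(OSiPh3)3 (10 mol %), ClCH2CH2Cl, 60 °C, dark, 5 added over 4 h
Reagents that add atoms: none
Why: Proposed new method: VO(OSiPh3)3 binds the tertiary carbinol of 5 and its V=O unit carries out the [3,3] oxygen transposition of a Meyer–Schuster rearrangement, giving VO(OSiPh3)2 allenolate 10 with oxygen now on C1'; the nucleophilic central carbon (C2') of 10 attacks the electrophilic trivalent iodine of 9 to give alkenyl iodane 11, and carboxylate-to-carbon ligand coupling at iodine expels PhI and forms the C2'–O bond next to the new C1' ketone, slow addition of 5 keeping protonation of 10 to the plain enone in check; the closest known reaction types are the vanadium-oxo Meyer–Schuster rearrangement with trapping of the allenolate by carbon electrophiles and the α-acyloxylation of ketone enols by PhI(OAc)2, which have not been merged on an allenolate.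

## Compound list

1 | 7-hydroxy-2H-chromen-2-one (umbelliferone) | Oc1ccc2ccc(=O)oc2c1 | starting material
2 | 7-hydroxy-8-iodo-2H-chromen-2-one | Oc1ccc2ccc(=O)oc2c1I | intermediate
3 | 8-iodo-7-methoxy-2H-chromen-2-one | COc1ccc2ccc(=O)oc2c1I | intermediate
4 | 2-methylbut-3-yn-2-ol | CC(C)(O)C#C | starting material
5 | 8-(3-hydroxy-3-methylbut-1-yn-1-yl)-7-methoxy-2H-chromen-2-one | COc1ccc2ccc(=O)oc2c1C#CC(C)(C)O | intermediate
6 | (diacetoxyiodo)benzene, PhI(OAc)2 | CC(=O)OI(OC(C)=O)c1ccccc1 | starting material
7 | 3-methylbut-2-enoic acid (senecioic acid) | CC(C)=CC(O)=O | starting material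
8 | [acetoxy(3-methylbut-2-enoyloxy)iodo]benzene (mixed acetate iodane) | CC(=O)OI(OC(=O)C=C(C)C)c1ccccc1 | intermediate
9 | [bis(3-methylbut-2-enoyloxy)iodo]benzene | CC(C)=CC(=O)OI(OC(=O)C=C(C)C)c1ccccc1 | intermediate
10 | oxobis(triphenylsiloxy)vanadium 1-(7-methoxy-2-oxo-2H-chromen-8-yl)-3-methylbuta-1,2-dien-1-olate, VO(OSiPh3)2(OC(Ar)=C=CMe2) | COc1ccc2ccc(=O)oc2c1C(O[V](=O)(O[Si](c1ccccc1)(c1ccccc1)c1ccccc1)O[Si](c1ccccc1)(c1ccccc1)c1ccccc1)=C=C(C)C | intermediate
11 | 7-methoxy-8-{3-methyl-2-[(3-methylbut-2-enoyloxy)(phenyl)iodanyl]but-2-enoyl}-2H-chromen-2-one (alkenyl iodane) | COc1ccc2ccc(=O)oc2c1C(=O)C(=C(C)C)I(OC(=O)C=C(C)C)c1ccccc1 | intermediate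
12 | kimcuongin, 1-(7-methoxy-2-oxo-2H-chromen-8-yl)-3-methyl-1-oxobut-2-en-2-yl 3-methylbut-2-enoate (achiral) | COc1ccc2ccc(=O)oc2c1C(=O)C(OC(=O)C=C(C)C)=C(C)C | target

## Step count and risks

Total step count: 5.
Longest linear sequence: 4 steps (steps 1, 2, 3 and 5, from 1 to 12); step 4 is a one-step side branch that makes reagent 9.

Three steps most likely to fail:

Risk 1, step 5 (the proposed new method). It may fail by protonation of 10 to the plain Meyer–Schuster enone or by unproductive breakdown of 11. The fallback uses known chemistry, sets out from 5 and comes back at 12. The tertiary alcohol of 5 is acylated with 3-methylbut-2-enoyl chloride (pyridine, DMAP, CH2Cl2, 0 °C to rt) to the propargylic ester 4-(7-methoxy-2-oxo-2H-chromen-8-yl)-2-methylbut-3-yn-2-yl 3-methylbut-2-enoate F1. F1 is then put through the established gold-catalysed oxidative 1,2-acyloxy migration of propargylic carboxylates (monovalent gold catalyst Ph3PAuNTf2 5 mol %, 8-methylquinoline N-oxide 1.5 equiv, ClCH2CH2Cl, rt). Oxygen transfer to the aryl-bound alkyne carbon and shift of the carboxylate onto the neighbouring carbon give 12 directly. Both ortho positions of the aryl group are blocked, so the usual cyclisation side path of aryl allenyl esters is closed.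

Risk 2, step 4 (ligand exchange with an unsaturated acid). The reagent may stay contaminated with 8 or decompose on concentration. The fallback sets out from 5 and 6 and comes back at 12; it swaps direct senecioate transfer for acetate transfer followed by acyl exchange. Step 5 is run with commercial PhI(OAc)2 6 in place of 9 under the same VO(OSiPh3)3 conditions. Through 10 and the acetate analogue of 11, 8-{2-[acetoxy(phenyl)iodanyl]-3-methylbut-2-enoyl}-7-methoxy-2H-chromen-2-one F2 (not isolated), this gives the enol acetate 1-(7-methoxy-2-oxo-2H-chromen-8-yl)-3-methyl-1-oxobut-2-en-2-yl acetate F3. Catalytic K2CO3 in MeOH at 0 °C cleaves the enol acetate to the diketone 1-(7-methoxy-2-oxo-2H-chromen-8-yl)-3-methylbutane-1,2-dione F4. LiN(SiMe3)2 (THF, −78 °C) removes the only enolisable hydrogen to give lithium 1-(7-methoxy-2-oxo-2H-chromen-8-yl)-3-methyl-1-oxobut-2-en-2-olate F5 (not isolated). 3-Methylbut-2-enoyl chloride acylates F5 on oxygen, the tetrasubstituted carbon being too hindered for C-acylation, to give 12.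

Risk 3, step 3 (coupling at the di-ortho-substituted C8 iodide). Glaser dimerisation of 4 may outrun the cross-coupling. The fallback sets out from 3 and 4 and comes back at 5; it leaves palladium catalysis for a stoichiometric copper route. Alkyne 4 is converted with CuI in aqueous NH3/EtOH into the preformed acetylide (3-hydroxy-3-methylbut-1-yn-1-yl)copper F6, which is filtered, dried and heated with 3 in pyridine at 110 °C under N2 (Castro–Stephens coupling). There is no free terminal alkyne and no oxidative dimerisation channel, and the method has long served for ortho-substituted aryl iodides.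

Further compounds
F1 | step 5 | 4-(7-methoxy-2-oxo-2H-chromen-8-yl)-2-methylbut-3-yn-2-yl 3-methylbut-2-enoate | COc1ccc2ccc(=O)oc2c1C#CC(C)(C)OC(=O)C=C(C)C
F2 | step 4 | 8-{2-[acetoxy(phenyl)iodanyl]-3-methylbut-2-enoyl}-7-methoxy-2H-chromen-2-one | COc1ccc2ccc(=O)oc2c1C(=O)C(=C(C)C)I(OC(C)=O)c1ccccc1
F3 | step 4 | 1-(7-methoxy-2-oxo-2H-chromen-8-yl)-3-methyl-1-oxobut-2-en-2-yl acetate | COc1ccc2ccc(=O)oc2c1C(=O)C(OC(C)=O)=C(C)C
F4 | step 4 | 1-(7-methoxy-2-oxo-2H-chromen-8-yl)-3-methylbutane-1,2-dione | COc1ccc2ccc(=O)oc2c1C(=O)C(=O)C(C)C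
F5 | step 4 | lithium 1-(7-methoxy-2-oxo-2H-chromen-8-yl)-3-methyl-1-oxobut-2-en-2-olate | COc1ccc2ccc(=O)oc2c1C(=O)C(O[Li])=C(C)C
F6 | step 3 | (3-hydroxy-3-methylbut-1-yn-1-yl)copper | CC(C)(O)C#C[Cu]
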